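**Strategy.** The pyran ring (ring C) is cut at O1–C2 and C4–C4a. Ring A then is 2-methoxyresorcinol, whose symmetry makes either hydroxyl and its ortho carbon the O1/C4a pair, with the other hydroxyl (para to C4a) becoming the 7-OH. C2–C3–C4, with C3 between two methylenes, is the chain of a 2-arylacrolein. A chiral primary-amine catalyst joins the two in one operation: Friedel–Crafts conjugate addition forms C4–C4a, enantioselective enamine protonation sets C3, and hemiacetal closure forms O1–C2. The precursor is the unprotected diphenol plus 2-(2,3,4,5-tetramethoxyphenyl)propenal; the C2 lactol hydroxyl is removed afterwards by ionic hydrogenation.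

Key step: step 3

Remark: chromane numbering (O1, C2, C3, C4, C4a, C5–C8, C8a) is used for all bicyclic compounds. The catalyst antipode in step 3 is to be assigned by a test reaction that shows the sense of induction; either one can be made from the corresponding tert-leucine.

**Step 1**
Reactants: 1 1,2,3,4-tetramethoxybenzene; 2 2-bromo-3,3-diethoxyprop-1-ene
Product: 5 1-(3,3-diethoxyprop-1-en-2-yl)-2,3,4,5-tetramethoxybenzene, via aryllithium 3 (not isolated), via arylzinc chloride 4 (not isolated)
Conditions: n-BuLi, TMEDA, THF, 0 °C; ZnCl2, 0 °C to rt; then the vinyl bromide, Pd(PPh3)4 (3 mol %), 50 °C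
Reagents that add atoms: n-butyllithium, CCCC[Li]; zinc dichloride, Cl[Zn]Cl
Why: Directed ortho-lithiation of 1 can only occur at C5/C6, which are equivalent by symmetry, and after transmetalation to zinc the aryl group is joined to the vinyl bromide of 2 by Negishi cross-coupling at zerovalent palladium, the diethyl acetal being inert to all three organometallic stages.

**Step 2**
Reactants: 5 1-(3,3-diethoxyprop-1-en-2-yl)-2,3,4,5-tetramethoxybenzene
Product: 6 2-(2,3,4,5-tetramethoxyphenyl)prop-2-enal
Conditions: 1 M aq. HCl, THF, 0 °C; extracted and used at once
Reagents that add atoms: water, O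
Why: Acid-catalysed acetal hydrolysis, the classical release of 2-arylacroleins from their acetals, should unmask the aldehyde without touching the aryl methyl ethers, and the ortho-methoxy group twists the aryl ring and slows dimerisation of the enal, which is nevertheless not stored.

**Step 3**
Reactants: 6 2-(2,3,4,5-tetramethoxyphenyl)prop-2-enal; 7 2-methoxybenzene-1,3-diol
Product: 9 (3S)-8-methoxy-3-(2,3,4,5-tetramethoxyphenyl)chromane-2,7-diol (lactol as C2 anomer mixture), via open-chain aldehyde 8 (not isolated)
Conditions: t-BuCH(NH2)CH2NEt2·TfOH (20 mol %) of the handedness that delivers (3S)-9, CHCl3, 0 °C, the diphenol in 2.5-fold excess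
Reagents that add atoms: none
Why: Proposed new method: the primary amine of the catalyst condenses with 6 to a catalyst-bound iminium ion, the ring carbon of 7 that is ortho to one hydroxyl and para to the other adds to its unsubstituted β-methylene (Friedel–Crafts conjugate addition, the C4–C4a bond), the resulting catalyst-bound enamine is protonated at its α-carbon, and hydrolysis releases aldehyde 8, whose ortho hydroxyl adds to the carbonyl (the O1–C2 bond) to give lactol 9, an overall addition in which every atom of 6 and 7 is retained. The closest known reaction types are the chiral primary-amine-catalysed Friedel–Crafts addition of indoles to α-substituted acroleins with enantioselective enamine protonation and the amine-catalysed annulation of electron-rich phenols with enals to chroman-2-ols; what is new is their merger on a phenol and an α-aryl acrolein. Ring C closes by reversible 6-exo-trig addition of the phenolic oxygen to the aldehyde carbon. C3 is set under catalyst control: the protonated diethylamino arm should deliver the proton intramolecularly to the Re face of the enamine α-carbon (priorities N-bearing carbon > aryl > CH2), which gives (S), while C2 forms as an inconsequential anomeric mixture that step 4 erases. The step needs C- over O-alkylation, a single annulation regiochemistry, mono-alkylation and a configurationally stable C3: oxa-Michael adducts revert, the twofold symmetry of 7 makes its two activated carbons and its two hydroxyls equivalent so that only the 7-hydroxy-8-methoxy pattern can arise, the excess of 7 suppresses a second alkylation at C6, and lactol closure shields the α-aryl aldehyde from renewed enamine formation.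

**Step 4**
Reactants: 9 (3S)-8-methoxy-3-(2,3,4,5-tetramethoxyphenyl)chromane-2,7-diol
Product: 10 (3S)-8-methoxy-3-(2,3,4,5-tetramethoxyphenyl)-3,4-dihydro-2H-chromen-7-ol
Conditions: Et3SiH (4 equiv), TFA (5 equiv), CH2Cl2, −20 °C to 0 °C
Reagents that add atoms: none
Why: Ionic hydrogenation of the lactol: TFA ionises C2 to the cyclic oxocarbenium ion and Et3SiH reduces it to the C2 methylene with the O1–C2 and C4–C4a bonds intact, and since C3 is not a reacting centre, low temperature and excess silane should let hydride capture outrun loss of the C3 proton so that the (S) configuration is carried through.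

**Compound list**
1 | 1,2,3,4-tetramethoxybenzene | COc1ccc(OC)c(OC)c1OC | starting material
2 | 2-bromo-3,3-diethoxyprop-1-ene (2-bromoacrolein diethyl acetal) | C=C(Br)C(OCC)OCC | starting material
3 | (2,3,4,5-tetramethoxyphenyl)lithium | [Li]c1cc(OC)c(OC)c(OC)c1OC | intermediate
4 | (2,3,4,5-tetramethoxyphenyl)zinc chloride | Cl[Zn]c1cc(OC)c(OC)c(OC)c1OC | intermediate
5 | 1-(3,3-diethoxyprop-1-en-2-yl)-2,3,4,5-tetramethoxybenzene | C=C(C(OCC)OCC)c1cc(OC)c(OC)c(OC)c1OC | intermediate
6 | 2-(2,3,4,5-tetramethoxyphenyl)prop-2-enal | C=C(C=O)c1cc(OC)c(OC)c(OC)c1OC | intermediate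
7 | 2-methoxybenzene-1,3-diol (2-methoxyresorcinol) | COc1c(O)cccc1O | starting material
8 | (2S)-3-(2,4-dihydroxy-3-methoxyphenyl)-2-(2,3,4,5-tetramethoxyphenyl)propanal | COc1cc([C@@H](C=O)Cc2ccc(O)c(OC)c2O)c(OC)c(OC)c1OC | intermediate
9 | (3S)-8-methoxy-3-(2,3,4,5-tetramethoxyphenyl)chromane-2,7-diol (both C2 anomers) | COc1cc([C@H]2C(O)Oc3c(ccc(O)c3OC)C2)c(OC)c(OC)c1OC | intermediate
10 | (3S)-8-methoxy-3-(2,3,4,5-tetramethoxyphenyl)-3,4-dihydro-2H-chromen-7-ol | COc1cc([C@H]2COc3c(ccc(O)c3OC)C2)c(OC)c(OC)c1OC | target

**Step count and risks**
Total step count: 4. Longest linear sequence: 4 steps (1 → 5 → 6 → 9 → 10).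

Steps most likely to fail:

1. Step 3 (Proposed new method). What may go wrong: weak facial discrimination in the proton transfer to a twisted α-aryl enamine, erosion of configuration at C3 by renewed enamine formation from 8, or consumption of the catalyst by aza-Michael addition to the enal. Fallback with known chemistry, setting out from 6 and 7 and coming back to the route at 10: diphenyl phosphate (10 mol %) in CH2Cl2 should promote the same conjugate Friedel–Crafts addition and hemiacetal closure without stereocontrol, giving racemic 8-methoxy-3-(2,3,4,5-tetramethoxyphenyl)chromane-2,7-diol F1. TsOH (cat.), toluene, 4 Å molecular sieves, 60 °C should then dehydrate it to the cyclic enol ether 8-methoxy-3-(2,3,4,5-tetramethoxyphenyl)-4H-chromen-7-ol F2, in which C3 is trigonal. Asymmetric hydrogenation of its C2=C3 bond with a chiral iridium phosphine–oxazoline catalyst, [Ir(cod)(tBu-PHOX)][B(C6H3(CF3)2)4], H2 (50 bar), CH2Cl2, with the ligand antipode chosen for the 3S product, should give 10; hydrogenation of chromene double bonds with such catalysts is an established reaction type.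

2. Step 4. What may go wrong: loss of the C3 proton from the oxocarbenium ion, which racemises C3 through the enol ether, or Friedel–Crafts capture of the oxocarbenium ion by the electron-rich ring A of a second molecule. Fallback setting out from 9 and coming back at 10: NaBH4 (EtOH, 0 °C) should reduce the open-chain aldehyde tautomer without ionising C2, giving (S)-4-[3-hydroxy-2-(2,3,4,5-tetramethoxyphenyl)propyl]-2-methoxybenzene-1,3-diol F3. Mitsunobu etherification (PPh3, DIAD, THF, 0 °C, high dilution) should then close ring C again by attack of the ortho phenol on the activated primary carbon, a displacement that cannot touch C3, and give 10.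

3. Step 2. What may go wrong: acid-promoted dimerisation or polymerisation of the α-aryl enal during acetal cleavage and concentration. Fallback setting out from 1 and coming back at 6, which reaches the enal under neutral conditions: NBS (MeCN, 0 °C to rt) should brominate one of the two equivalent free positions of 1 to give 1-bromo-2,3,4,5-tetramethoxybenzene F4. Mg (THF) should convert it into (2,3,4,5-tetramethoxyphenyl)magnesium bromide F5. This reagent (2.5 equiv, CuI 10 mol %, THF/toluene, reflux) should add across prop-2-yn-1-ol (C#CCO) by hydroxyl-directed carbomagnesiation to give, after aqueous NH4Cl, 2-(2,3,4,5-tetramethoxyphenyl)prop-2-en-1-ol F6; the equivalent of Grignard reagent that deprotonates the alcohol returns as 1. MnO2 (CH2Cl2, rt) should oxidise the allylic alcohol to 6, and the filtered solution would be taken directly into step 3.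

**Further compounds**
F1 | step 3 | racemic 8-methoxy-3-(2,3,4,5-tetramethoxyphenyl)chromane-2,7-diol | COc1cc(C2C(O)Oc3c(ccc(O)c3OC)C2)c(OC)c(OC)c1OC
F2 | step 3 | 8-methoxy-3-(2,3,4,5-tetramethoxyphenyl)-4H-chromen-7-ol | COc1cc(C2=COc3c(ccc(O)c3OC)C2)c(OC)c(OC)c1OC
F3 | step 4 | (S)-4-[3-hydroxy-2-(2,3,4,5-tetramethoxyphenyl)propyl]-2-methoxybenzene-1,3-diol | COc1cc([C@@H](CO)Cc2ccc(O)c(OC)c2O)c(OC)c(OC)c1OC
F4 | step 2 | 1-bromo-2,3,4,5-tetramethoxybenzene | COc1cc(Br)c(OC)c(OC)c1OC
F5 | step 2 | (2,3,4,5-tetramethoxyphenyl)magnesium bromide | Br[Mg]c1cc(OC)c(OC)c(OC)c1OC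
F6 | step 2 | 2-(2,3,4,5-tetramethoxyphenyl)prop-2-en-1-ol | C=C(CO)c1cc(OC)c(OC)c(OC)c1OC
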